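Write the balance of the left-handed substrate, of which the flask holds less than of partner.

| flask | left-handed substrate | right-handed substrate | partner | free catalyst | added ligand | remark | time |
|---|---|---|---|---|---|---|---|
| Tuesday's | 12 mM | 12 mM | 1.7 equiv | 0.05 mol% | 7.1 µM | run made earlier |  |
| Monday's | 12 mM | 12 mM | 2.6 equiv | 0.05 mol% | 7.1 µM | run made earlier |  |
| flask | 12 mM | 12 mM | 1.20 equiv | 0.05 mol% | 7.1 µM |  | 2.0 h |

- Tuesday's (time / min: right-handed substrate / %, left-handed substrate / %): 10.0: 50.5, 49.4; 25.0: 49.8, 47.5; 50.0: 49.9, 44.7; 80.0: 49.9, 42.4
- Monday's (time / min: right-handed substrate / %, left-handed substrate / %): 10.0: 50.0, 48.5; 25.0: 49.0, 45.9; 50.0: 50.2, 42.6; 80.0: 50.3, 38.5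

(scatter of a reading: 0.3 percentage points)

- free catalyst is single-handed; left-handed substrate and right-handed substrate are mirror images of each other, charged as a racemate, each of them at the stated concentration
- the analysis behind the earlier runs scatters by 0.3 percentage points, standard deviation

1. whether the excess of right-handed substrate over left-handed substrate among what is left of the two reaches 99% by 2.0 h (yes / no)
2. the highest excess of right-handed substrate over left-handed substrate among what is left of the two up to 2.0 h

In both earlier runs the right-handed substrate stays near 49.9%, so I take it as the level from which the left-handed substrate started. I follow the index Λ = ln([right-handed substrate]/[left-handed substrate]). At the last reading, Tuesday's run has Λ = 0.163 and Monday's run 0.267. That is a ratio of 1.64 as read, against 1.53 in partner. So I write the loss as pseudo-first-order in the left-handed substrate, with a rate proportional to the equivalents of partner, while loading and ligand stay as in both runs. The last readings of the two runs, pooled, give 0.0750 h⁻¹ per equivalent for κ, the index gained per equivalent of partner per unit time.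

For the flask my reckoning gives Λ = 0.180, which is an excess of 8.98% at the end, where it is highest. The wanted excess needs Λ = 5.29, far more than my reckoning gives, so I say no.

The forecast also says no, with a top of 8.7% (from 7.3% to 10.2%), lower than mine, from a reckoning of “about 0.175 after slight partner depletion”.

The flask gives no and a top of 8.44%, inside the forecast's range. At 2.00 h the partner in the flask stands at 72% of its charge. The index that follows from the flask's top is 0.169, which is 0.940 of what κ gave.

    free catalyst + right-handed substrate ⇌ catalyst intermediate B (K = 50.0 M⁻¹, k = 9.60 × 10⁵ M⁻¹ h⁻¹)
    partner + catalyst intermediate B → free catalyst + right-handed product (k = 930 M⁻¹ h⁻¹)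
    free catalyst + added ligand ⇌ idle complex, settled at all times (K = 2.10 × 10⁵ M⁻¹)
    partner → decomposed reagent (k = 0.0890 h⁻¹)
    free catalyst + left-handed substrate ⇌ catalyst intermediate A (K = 180 M⁻¹, k = 4.50 × 10⁶ M⁻¹ h⁻¹)
    partner + catalyst intermediate A → free catalyst + left-handed product (k = 31000 M⁻¹ h⁻¹)

In the neighbouring flask with 2.00 equiv of partner, κ gives Λ = 0.300, an excess of 14.9%. The computed top in that neighbouring flask is 14.3%, above the forecast's range for the flask.

The readings come from a simulation for substances that don't exist; scatter was added.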